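The amounts in this flask start as undissolved solid, so what stands in it at a given time depends on how fast material arrives and how fast it leaves.

the same everywhere: solid substrate 0.017 M; catalyst 2.6 mM; added ligand 4.5 mM
- birch: the very flask that is asked about, followed so far
- flask: time 4.0 h

birch run (percent of the solid substrate charged)

| time / min | target / % | isomer of the product / % |
|---|---|---|
| 3.00 | 0 | 0 |
| 8.00 | 6 | 0 |
| 20.0 | 17 | 3 |
| 40.0 | 29 | 1 |

(scatter of a reading: 1.5 percentage points)

- given per volume of solution although it is solid: solid substrate
- at the start none of the solid substrate is in solution

* share of target in target plus isomer of the product at 6.0 min
* share of target in target plus isomer of the product at 4.0 h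
* which of target and isomer of the product there is more of at 4.0 h

In the birch run, which is this same flask followed so far, target climbed from 6% at 8.00 min to 17% over the next 12.0 min, and then to 29% over the following 20.0 min, a slower climb. I treated target as a tank with an inflow and an outflow proportional to its level, the pseudo-first-order picture, in which the slope drops as the level rises. I named the drain time, the rise in mean level between those two intervals divided by the drop in slope, and reckoned it at 36.3 min. With a scatter of 1.5 percentage points on each reading this was a rough figure, and a falling inflow could have bent the curve in the same way. While inflow exceeds level over drain time, target rises; once inflow falls below that, control passes to the loss and target decays. The latest time is 6.61 drain times, so I committed to isomer of the product ahead at 4.0 h, while early on, with isomer reading 0% at 8.00 min, I expected nearly pure target.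

The forecast gave 96% at 6.0 min and 84% at 4.0 h, with target ahead, and said: “The runs cannot distinguish parallel formation from slow isomerisation of the target.” We agreed early and parted late.

The flask gave 99.3% and 1.68%, with isomer of the product ahead.

    catalyst + other conformer → catalyst + isomer of the product (k = 0.322 M⁻¹ s⁻¹)
    starting material + catalyst → catalyst + target (k = 0.500 M⁻¹ s⁻¹)
    starting material ⇌ other conformer (K = 1.50, k = 8.63 × 10⁻⁵ s⁻¹)
    solid substrate ⇌ starting material, rate k4*(cs4 - [starting material]) while solid is left; crystals form when [starting material] > cs4 (solubility = 14.0 mM, k = 0.00101 s⁻¹)
    catalyst + added ligand ⇌ idle complex (K = 429 M⁻¹, k = 0.514 M⁻¹ s⁻¹)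
    catalyst + target → catalyst + over-reaction product (k = 0.558 M⁻¹ s⁻¹)

At 0.227 h target was made 3.23 times faster than it was used up, but its half-life towards over-reaction product, with the catalyst as charged, was 0.13 h, short against 4.0 h, and at 4.00 h the flask held 0.191% target beside 88.5% over-reaction product. In the further flask with 0.0010 M of catalyst, the catalyst outside the idle complex at 4.00 h was lower than in this flask by a factor of 3.01, which stretches my rough drain time to about 109 min and makes the same 4.0 h about 2.20 such drain times, and that flask held 12.0% target, a share of 41.1%.

The readings were computed for an exercise, noise included.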